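# Triumbelletin: proposed total synthesis through a vinylketene–ynol ether benzannulation

## Structural features

Triumbelletin is built from three 2H-chromen-2-one (coumarin) units, called here unit A (terminal, ether-linked), unit B (central) and unit C (terminal, carbon-linked). O7 of unit A is bound to C3 of the pyranone ring of unit B as an enol aryl ether. C8 of unit B is bound directly to C8 of unit C, and units B and C each keep a free 7-OH. There is no stereocentre; the only stereogenic element is the C8(B)–C8(C) axis, which carries four ortho oxygen substituents (O1 and O7 on each side). The fragile groups are the three lactones (opened by hydroxide, alkoxides and amines), the three C3=C4 double bonds (reducible, prone to UV photodimerisation) and the two oxidisable phenols. The real difficulty is double: a tetra-ortho-oxygenated biaryl bond between two electron-poor rings, and the differentiation of units B and C, which are the same 8-substituted 7-hydroxycoumarin except for the aryloxy group at C3 of unit B. The key step exploits the substitution pattern of the carbocycle of unit B: C8a (O), C8 (aryl), C7 (O), C6 (H), C5 (H), C4a (carbon branch C4). A vinylketene (supplying C8a, C6, C5, C4a) and a 1-alkoxy-2-arylalkyne (supplying C7, C8) assemble exactly this pattern in a benzannulation, delivering a free OH at C8a, an ether at C7, and a biaryl bond inherited from an unhindered aryl–alkyne bond.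

## Logic of the disconnections

**22 ⇒ 21.** The O–CH3 bond at O7 of unit C and the O–CH2CH3 bond at O7 of unit B are introduced retrosynthetically.
- Reason: a free OH next to the alkyne would cyclise onto it in step 3, and free phenols would be acylated in steps 6 and 9.
- Gain: none in skeleton, only in chemoselectivity.
- Demand: the last step must cleave two alkyl aryl ethers beside the axis without touching three lactones and the sp2–O–sp2 ether.

**21 ⇒ 16 + 19.** The C3=C4 and O1–C2 bonds of the pyranone ring of unit B are cut.
- Reason: unit A leaves together with the enol ether oxygen, so the C3–O bond never has to be made by substitution on a coumarin. In 19 that oxygen sits on an sp3 carbon.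
- Gain: three coumarin units reduce to one biaryl salicylaldehyde and one simple acid.
- Demand: 16 must carry exactly one free OH, and it must be the one ortho to the aldehyde.

**16 ⇒ 5 + 10 (key).** The bonds C8–C8a, C7–C6 and C8a–C4a of the carbocycle of unit B are cut, and also C6–C5, which arises from a 1,2-shift.
- In one sentence: the carbocycle of unit B is grown by a vinylketene–ynol ether benzannulation onto the alkyne of 5.
- Reason: the hindered axis is not made by joining two finished rings but is the former aryl–C(sp) bond of 5.
- The same operation places the aryl group between the two oxygens, leaves only O at C8a free, and puts the C4 carbon ortho to that OH. It also makes units B and C different by construction.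
- Gain: a tetra-ortho-substituted unsymmetrical biaryl reduces to one coumarin alkyne and a five-carbon open chain.
- Demand: the transient ketene must be captured by a shielded alkyne faster than it is lost, and ketene generation must spare the coumarin chromophore.

**5 ⇒ 3 + 4.** The C8(C)–C(sp) bond is cut.
- Reason: the incoming carbon is linear and small, so the two ortho oxygens of unit C matter little.
- Gain: back to a halogenated derivative of 1 and a two-carbon reagent that brings C7, C8 and O7 of unit B.
- Demand: a neutral to basic, water-free coupling and work-up, because the product is sensitive to hydration.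

**3 ⇒ 2 ⇒ 1.** The O7–CH3 and C8–I bonds are cut.
- Reason: C8 is the most nucleophilic position of the phenoxide of 1.
- Gain: unit C comes complete from 1.
- Demand: mono-iodination at C8 rather than C6.

**10 ⇒ 8 ⇒ 6 + 7.** The C=N2 bond and then the C=C bond are cut.
- Reason: diazo transfer onto a methyl enone avoids diazomethane, and a stabilised ylide sets the E-alkene.
- Atom origin: 7 supplies C8a, O1, C6 and C5; 6 supplies C4a and the masked C4.
- Demand: kinetic enolisation at the methyl group and survival of the acetal.

**19 ⇒ 18 ⇒ 1 + 17.** The ester C–O bond and then the O7(A)–CH2 bond are cut.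
- Reason: phenol alkylation makes the future C3–O–C7 ether under trivial conditions, and 17 supplies C3 and C2 of unit B.
- Gain: unit A also comes complete from 1.
- Demand: release of the acid without aqueous base.

## Other disconnections considered

**Alternative 1:** (the first that comes to mind) The C8(B)–C8(C) bond is cut between two finished coumarins.
- Forward key step: Suzuki–Miyaura coupling of 7-methoxy-8-(pinacolboryl)coumarin A1 with 7-ethoxy-8-iodo-3-(coumarin-7-yloxy)coumarin A2, giving 21.
- Reductive elimination would have to join two aryl ligands that each carry two ortho oxygens.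
- Transmetalation of a di-ortho-substituted boronate is slow. 2,6-Dioxygenated arylboron compounds also lose boron readily under the aqueous base that would open the lactones.
- A2 needs its own sequence of ring construction, protection and regioselective iodination, so no steps are saved.
- The chosen plan makes the same axis as an aryl–alkynyl bond, where steric demand is minimal.

**Alternative 2:** The same axis is cut down to two free phenols.
- Forward key step: anodic dehydrogenative cross-coupling of 1 with 7-hydroxy-3-(coumarin-7-yloxy)coumarin A3, giving 22 directly.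
- The plan is very short, but cross-selectivity in phenol–phenol oxidation rests on one partner being easier to oxidise and the other being the better nucleophile.
- In 1 and A3 the phenolic rings are electronically almost identical, because the aryloxy group sits on the remote pyranone carbon.
- A statistical spread over the homodimer A4 of 1, the homodimer A5 of A3 and 22 must therefore be expected, further divided by C6, C8 and O attack.
- The lactone acceptor raises the oxidation potentials, so the product biphenols would be oxidised in the same window.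
- The chosen plan has no homo-/cross-coupling problem, because only one ring is formed.

**Alternative 3:** Both pyranone rings are cut in a two-directional plan, back to the C2-symmetric 2,2'-dihydroxy-6,6'-dimethoxybiphenyl-3,3'-dicarbaldehyde A6.
- Forward key step: two different annulations on A6, one Perkin condensation with 19 and one Wittig olefination–lactonisation, then dealkylation to 22.
- The axis would be easy, being a homocoupling.
- However, the two salicylaldehyde halves are homotopic and are electronically insulated by the nearly orthogonal axis.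
- The first annulation therefore cannot be stopped selectively at the mono stage, and it does not bias the second.
- The desymmetrisation is statistical at the most valuable intermediate. The chosen plan builds the two halves at different times, so they are never equivalent.

Key step: step 6

Assumption: the SMILES defines no configuration at the C8(B)–C8(C) axis, so the racemic mixture of atropisomers is taken as the target.

## Route

Step 1
Reactants: 1 umbelliferone (7-hydroxy-2H-chromen-2-one)
Product: 2 7-hydroxy-8-iodo-2H-chromen-2-one
Conditions: I2, KI, 20% aq NH3, 0 °C to rt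
Reagents that add atoms: iodine, [I][I]
Why: Electrophilic aromatic iodination of the phenoxide; C8, flanked by O7 and O1, is the most nucleophilic carbon (the analogue of C1 in 2-naphthol), and one equivalent of iodine should limit di-iodination.

Step 2
Reactants: 2 7-hydroxy-8-iodo-2H-chromen-2-one
Product: 3 8-iodo-7-methoxy-2H-chromen-2-one
Conditions: MeI, K2CO3, acetone, reflux
Reagents that add atoms: iodomethane, CI
Why: Williamson ether synthesis on an acidic phenol; the mask prevents cyclisation of the phenol onto the alkyne in step 3 and acylation by the ketene in step 6.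

Step 3
Reactants: 3 8-iodo-7-methoxy-2H-chromen-2-one; 4 ethoxyacetylene (ethoxyethyne)
Product: 5 8-(ethoxyethynyl)-7-methoxy-2H-chromen-2-one
Conditions: PdCl2(PPh3)2 (cat.), CuI (cat.), Et3N, THF, rt to 40 °C
Reagents that add atoms: none
Why: Sonogashira coupling of a terminal ynol ether with an aryl iodide; oxidative addition of zerovalent palladium into the C–I bond is fast and the linear acetylide tolerates the two ortho oxygens. The medium stays basic and dry, and 5 is purified on base-washed silica to avoid hydration.

Step 4
Reactants: 6 2,2-dimethoxyacetaldehyde; 7 1-(triphenylphosphoranylidene)propan-2-one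
Product: 8 (E)-5,5-dimethoxypent-3-en-2-one
Conditions: CH2Cl2, rt
Reagents that add atoms: none
Why: Wittig olefination with a stabilised ylide, which should give the E-enone under thermodynamic control of the oxaphosphetane; the acetal is inert to these neutral conditions.

Step 5
Reactants: 8 (E)-5,5-dimethoxypent-3-en-2-one
Product: 10 (E)-1-diazo-5,5-dimethoxypent-3-en-2-one, via trifluoroacetyl diketone 9 (not isolated)
Conditions: LiN(SiMe3)2, THF, −78 °C, then CF3CO2CH2CF3; dilute HCl wash; then MsN3, Et3N, H2O, MeCN, rt
Reagents that add atoms: methanesulfonyl azide, CS(=O)(=O)N=[N+]=[N-]; 2,2,2-trifluoroethyl trifluoroacetate, FC(F)(F)COC(=O)C(F)(F)F (its CF3CO group stays only in 9)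
Why: Detrifluoroacetylative (Regitz-type deacylative) diazo transfer: kinetic deprotonation at the methyl group, Claisen-type trifluoroacetylation to 9, then diazo transfer with loss of the activating acyl group. The method avoids diazomethane, which would add across the enone C=C.

Step 6
Reactants: 5 8-(ethoxyethynyl)-7-methoxy-2H-chromen-2-one; 10 (E)-1-diazo-5,5-dimethoxypent-3-en-2-one
Product: 16 4-ethoxy-2-hydroxy-3-(7-methoxy-2-oxo-2H-chromen-8-yl)benzaldehyde, via vinylketene 11 (not isolated), via alkenylcyclobutenone 12 (not isolated), via dienylketene 13 (not isolated), via cyclohexadienone 14 (not isolated), via phenol acetal 15 (not isolated)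
Conditions: ClCH2CH2Cl, hν (450 nm LED), rt, slow addition of 10 to 5; then 80 °C (dark); then 1 M HCl, THF, rt
Reagents that add atoms: water, O
Why: Visible-light Wolff rearrangement of 10 (loss of N2, alkenyl shift) gives vinylketene 11, whose electrophilic ketene carbon is attacked by the aryl-bearing nucleophilic carbon of ynol ether 5 in a regiospecific (2+2) cycloaddition to give 12. On heating, reversible 4π electrocyclic opening of 12 gives 13, 6π electrocyclic closure forms the C8a–C4a bond of 14, enolisation gives 15, and the acid wash unmasks the aldehyde of 16. The closest known reaction type is the Danheiser benzannulation in its diazo ketone variant with alkoxy- and siloxyalkynes, and the only extension here is that the alkyne substituent is a di-ortho-substituted aryl group. One ring is closed, the carbocycle of unit B, by a thermal six-electron disrotatory electrocyclisation of a dienylketene, with four ring atoms from 10 and two from 5. No stereocentre persists: C4 of 12 and the sp3 carbon of 14 are erased on aromatisation and the axis forms as a racemate. The step needs regioselectivity, and the polarisation of 5 by its oxygen lone pair against the ketene carbonyl carbon places the aryl group between OH and OEt, while the E-alkene of 10 places the acetal carbon at the ring terminus next to the free OH. The step also needs chemoselectivity: 450 nm light reaches the long-wavelength band of the diazo ketone but not the coumarin chromophore, slow addition keeps 11 dilute against dimerisation, and the phenol appears only in the dark thermal stage after 10 is consumed, which limits ketene acylation. Sterically, all new bonds are formed at sp or unhindered sp2 carbons, so the ortho oxygens of unit C do not clash as they would when two finished rings are joined.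

Step 7
Reactants: 1 umbelliferone; 17 tert-butyl bromoacetate
Product: 18 tert-butyl 2-[(2-oxo-2H-chromen-7-yl)oxy]acetate
Conditions: K2CO3, acetone, reflux
Reagents that add atoms: none
Why: Williamson alkylation of the phenoxide with an activated primary bromide; the weak base leaves the lactone closed.

Step 8
Reactants: 18 tert-butyl 2-[(2-oxo-2H-chromen-7-yl)oxy]acetate
Product: 19 2-[(2-oxo-2H-chromen-7-yl)oxy]acetic acid
Conditions: CF3CO2H, CH2Cl2, rt
Reagents that add atoms: none
Why: Acidolysis of a tert-butyl ester through the tert-butyl cation; it avoids aqueous base, so the lactone is never opened.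

Step 9
Reactants: 16 4-ethoxy-2-hydroxy-3-(7-methoxy-2-oxo-2H-chromen-8-yl)benzaldehyde; 19 2-[(2-oxo-2H-chromen-7-yl)oxy]acetic acid
Product: 21 7-ethoxy-8-(7-methoxy-2-oxo-2H-chromen-8-yl)-3-[(2-oxo-2H-chromen-7-yl)oxy]-2H-chromen-2-one, via aryl ester 20 (not isolated)
Conditions: Ac2O, Et3N, 120 °C
Reagents that add atoms: none
Why: Perkin–Oglialoro coumarin synthesis: the anhydride activates 19, the only free phenol of 16 is acylated to 20, and the OCH2 group of 20 undergoes amine-mediated intramolecular aldol condensation with the neighbouring aldehyde, followed by dehydration. Closure is a six-membered ring formation and no other OH or enolisable site competes.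

Step 10
Reactants: 21 7-ethoxy-8-(7-methoxy-2-oxo-2H-chromen-8-yl)-3-[(2-oxo-2H-chromen-7-yl)oxy]-2H-chromen-2-one
Product: 22 triumbelletin
Conditions: BBr3 (excess), CH2Cl2, −78 °C to rt; then H2O
Reagents that add atoms: none
Why: Lewis acid cleavage of alkyl aryl ethers by bromide attack at the methyl and ethyl carbons. The C3–O–C7 ether has no sp3 carbon and cannot be cleaved this way, and the lactone–boron complexes are released unchanged on aqueous work-up.

## Compound list

1 | umbelliferone (7-hydroxy-2H-chromen-2-one) | O=c1ccc2ccc(O)cc2o1 | starting material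
2 | 7-hydroxy-8-iodo-2H-chromen-2-one | O=c1ccc2ccc(O)c(I)c2o1 | intermediate
3 | 8-iodo-7-methoxy-2H-chromen-2-one | O=c1ccc2ccc(OC)c(I)c2o1 | intermediate
4 | ethoxyacetylene | C#COCC | starting material
5 | 8-(ethoxyethynyl)-7-methoxy-2H-chromen-2-one | CCOC#Cc1c(OC)ccc2ccc(=O)oc12 | intermediate
6 | 2,2-dimethoxyacetaldehyde | COC(OC)C=O | starting material
7 | 1-(triphenylphosphoranylidene)propan-2-one | CC(=O)C=P(c1ccccc1)(c1ccccc1)c1ccccc1 | starting material
8 | (E)-5,5-dimethoxypent-3-en-2-one | COC(OC)/C=C/C(C)=O | intermediate
9 | (E)-1,1,1-trifluoro-7,7-dimethoxyhept-5-ene-2,4-dione | COC(OC)/C=C/C(=O)CC(=O)C(F)(F)F | intermediate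
10 | (E)-1-diazo-5,5-dimethoxypent-3-en-2-one | COC(OC)/C=C/C(=O)C=[N+]=[N-] | intermediate
11 | (E)-5,5-dimethoxypenta-1,3-dien-1-one (vinylketene) | O=C=C/C=C/C(OC)OC | intermediate
12 | 4-[(E)-3,3-dimethoxyprop-1-enyl]-3-ethoxy-2-(7-methoxy-2-oxo-2H-chromen-8-yl)cyclobut-2-en-1-one (racemic) | CCOC1=C(C(=O)C1/C=C/C(OC)OC)c1c(OC)ccc2ccc(=O)oc12 | intermediate
13 | 3-ethoxy-7,7-dimethoxy-2-(7-methoxy-2-oxo-2H-chromen-8-yl)hepta-1,3,5-trien-1-one (dienylketene, ketenyl and vinyl groups cis on C3=C4, C5=C6 E) | O=C=C(c1c(OC)ccc2ccc(=O)oc12)/C(OCC)=C\C=C\C(OC)OC | intermediate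
14 | 6-(dimethoxymethyl)-3-ethoxy-2-(7-methoxy-2-oxo-2H-chromen-8-yl)cyclohexa-2,4-dien-1-one (racemic) | CCOC1=C(C(=O)C(C=C1)C(OC)OC)c1c(OC)ccc2ccc(=O)oc12 | intermediate
15 | 8-[3-(dimethoxymethyl)-6-ethoxy-2-hydroxyphenyl]-7-methoxy-2H-chromen-2-one (racemic axis) | CCOc1ccc(C(OC)OC)c(O)c1-c1c(OC)ccc2ccc(=O)oc12 | intermediate
16 | 4-ethoxy-2-hydroxy-3-(7-methoxy-2-oxo-2H-chromen-8-yl)benzaldehyde (racemic axis) | CCOc1ccc(C=O)c(O)c1-c1c(OC)ccc2ccc(=O)oc12 | intermediate
17 | tert-butyl bromoacetate | CC(C)(C)OC(=O)CBr | starting material
18 | tert-butyl 2-[(2-oxo-2H-chromen-7-yl)oxy]acetate | CC(C)(C)OC(=O)COc1ccc2ccc(=O)oc2c1 | intermediate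
19 | 2-[(2-oxo-2H-chromen-7-yl)oxy]acetic acid | OC(=O)COc1ccc2ccc(=O)oc2c1 | intermediate
20 | 3-ethoxy-6-formyl-2-(7-methoxy-2-oxo-2H-chromen-8-yl)phenyl 2-[(2-oxo-2H-chromen-7-yl)oxy]acetate | CCOc1ccc(C=O)c(OC(=O)COc2ccc3ccc(=O)oc3c2)c1-c1c(OC)ccc2ccc(=O)oc12 | intermediate
21 | 7-ethoxy-8-(7-methoxy-2-oxo-2H-chromen-8-yl)-3-[(2-oxo-2H-chromen-7-yl)oxy]-2H-chromen-2-one (racemic axis) | CCOc1ccc2cc(Oc3ccc4ccc(=O)oc4c3)c(=O)oc2c1-c1c(OC)ccc2ccc(=O)oc12 | intermediate
22 | triumbelletin (racemic axis) | O=c1ccc2ccc(Oc3cc4ccc(O)c(-c5c(O)ccc6ccc(=O)oc56)c4oc3=O)cc2o1 | target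

## Step count and least certain steps

Total step count: 10. Longest linear sequence: 6 steps (steps 1, 2, 3, 6, 9, 10).

**Step 6 (key step).**
- Most likely failure: capture of the short-lived ketene 11 by 5 is too slow. The nucleophilic alkyne carbon carries a twisted, di-ortho-substituted and conjugating aryl group. Ketene dimerisation, acylation of the product phenol and residual light absorption by the coumarin could then consume the material.
- Fallback (from 3, back to the route at 22): the axis is made on a simple arene and unit B is completed afterwards.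
- Suzuki–Miyaura coupling of 3 with commercial (2,6-dimethoxyphenyl)boronic acid (Pd(OAc)2, SPhos, K3PO4, toluene, 100 °C) would give 8-(2,6-dimethoxyphenyl)-7-methoxy-2H-chromen-2-one F1.
- Rieche formylation (Cl2CHOMe, TiCl4, CH2Cl2) of the more electron-rich ring would give 2,4-dimethoxy-3-(7-methoxy-2-oxo-2H-chromen-8-yl)benzaldehyde F2.
- Chelation-controlled cleavage of the methoxy group ortho to the aldehyde with BCl3 would give 2-hydroxy-4-methoxy-3-(7-methoxy-2-oxo-2H-chromen-8-yl)benzaldehyde F3.
- Condensation with 19 as in step 9 would give 7-methoxy-8-(7-methoxy-2-oxo-2H-chromen-8-yl)-3-[(2-oxo-2H-chromen-7-yl)oxy]-2H-chromen-2-one F4, and BBr3 would give 22.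

**Step 3.**
- Most likely failure: slow coupling at the di-ortho-substituted iodide lets copper-mediated oxidative homocoupling of 4 compete. Hydration of the electron-rich triple bond during work-up or chromatography is a second loss channel.
- Fallback (from 3, back at 5): the triple bond is made by elimination instead of by coupling an alkyne.
- Suzuki–Miyaura coupling of 3 with commercial (E)-2-(2-ethoxyvinyl)-4,4,5,5-tetramethyl-1,3,2-dioxaborolane (PdCl2(dppf), K3PO4, dioxane) would give 8-[(E)-2-ethoxyethenyl]-7-methoxy-2H-chromen-2-one F5.
- Addition of Br2 at −78 °C to the enol ether, which is far more nucleophilic than the coumarin C3=C4 bond, would give 8-(1,2-dibromo-2-ethoxyethyl)-7-methoxy-2H-chromen-2-one F6.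
- Et3N would remove the first HBr through the oxocarbenium ion to give 8-(1-bromo-2-ethoxyethenyl)-7-methoxy-2H-chromen-2-one F7.
- KOtBu (THF, −78 to 0 °C) would remove the second HBr to give 5.

**Step 9.**
- Most likely failure: acetylation of the phenol, which is shielded by the neighbouring aryl group and hydrogen-bonded to the aldehyde, outruns acylation by activated 19. Ring closure would then never start.
- Fallback (from 1 and 16, back at 21): the C3=C4 bond is made first and intermolecularly, and the lactone second.
- Rh2(OAc)4-catalysed O–H insertion of ethyl diazo(diethoxyphosphoryl)acetate into 1 would give ethyl 2-(diethoxyphosphoryl)-2-[(2-oxo-2H-chromen-7-yl)oxy]acetate F8.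
- Horner–Wadsworth–Emmons olefination of 16 with F8 (LiCl, DBU, MeCN) would give ethyl 3-[4-ethoxy-2-hydroxy-3-(7-methoxy-2-oxo-2H-chromen-8-yl)phenyl]-2-[(2-oxo-2H-chromen-7-yl)oxy]prop-2-enoate F9 as a mixture of alkene isomers.
- The isomer with aryl and ester cis lactonises directly. The other is funnelled by thermal isomerisation in refluxing N,N-diethylaniline, giving 21.

**Step 10.**
- Most likely failure: incomplete cleavage of the two ethers beside the axis, because BBr3 is tied up by three lactone carbonyls and the boron complexes may precipitate. Long exposure also risks lactone opening.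
- Fallback (from 16, back at 22): the ethers are removed before the third unit is attached.
- BBr3 on 16 would give 2,4-dihydroxy-3-(7-hydroxy-2-oxo-2H-chromen-8-yl)benzaldehyde F10.
- Perkin condensation with 19 in Ac2O/Et3N closes the lactone at the only OH ortho to the aldehyde and acetylates the other two phenols. This would give 2-oxo-8-(7-acetoxy-2-oxo-2H-chromen-8-yl)-3-[(2-oxo-2H-chromen-7-yl)oxy]-2H-chromen-7-yl acetate F11.
- Mild acid methanolysis (HCl, MeOH, rt) would give 22.

## Further compounds

F1 | step 6 | 8-(2,6-dimethoxyphenyl)-7-methoxy-2H-chromen-2-one | COc1cccc(OC)c1-c1c(OC)ccc2ccc(=O)oc12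
F2 | step 6 | 2,4-dimethoxy-3-(7-methoxy-2-oxo-2H-chromen-8-yl)benzaldehyde | COc1ccc(C=O)c(OC)c1-c1c(OC)ccc2ccc(=O)oc12
F3 | step 6 | 2-hydroxy-4-methoxy-3-(7-methoxy-2-oxo-2H-chromen-8-yl)benzaldehyde | COc1ccc(C=O)c(O)c1-c1c(OC)ccc2ccc(=O)oc12
F4 | step 6 | 7-methoxy-8-(7-methoxy-2-oxo-2H-chromen-8-yl)-3-[(2-oxo-2H-chromen-7-yl)oxy]-2H-chromen-2-one | COc1ccc2cc(Oc3ccc4ccc(=O)oc4c3)c(=O)oc2c1-c1c(OC)ccc2ccc(=O)oc12
F5 | step 3 | 8-[(E)-2-ethoxyethenyl]-7-methoxy-2H-chromen-2-one | CCO/C=C/c1c(OC)ccc2ccc(=O)oc12
F6 | step 3 | 8-(1,2-dibromo-2-ethoxyethyl)-7-methoxy-2H-chromen-2-one | CCOC(Br)C(Br)c1c(OC)ccc2ccc(=O)oc12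
F7 | step 3 | 8-(1-bromo-2-ethoxyethenyl)-7-methoxy-2H-chromen-2-one | CCOC=C(Br)c1c(OC)ccc2ccc(=O)oc12
F8 | step 9 | ethyl 2-(diethoxyphosphoryl)-2-[(2-oxo-2H-chromen-7-yl)oxy]acetate | CCOC(=O)C(Oc1ccc2ccc(=O)oc2c1)P(=O)(OCC)OCC
F9 | step 9 | ethyl 3-[4-ethoxy-2-hydroxy-3-(7-methoxy-2-oxo-2H-chromen-8-yl)phenyl]-2-[(2-oxo-2H-chromen-7-yl)oxy]prop-2-enoate | CCOC(=O)C(Oc1ccc2ccc(=O)oc2c1)=Cc1ccc(OCC)c(c1O)-c1c(OC)ccc2ccc(=O)oc12
F10 | step 10 | 2,4-dihydroxy-3-(7-hydroxy-2-oxo-2H-chromen-8-yl)benzaldehyde | O=Cc1ccc(O)c(c1O)-c1c(O)ccc2ccc(=O)oc12
F11 | step 10 | 2-oxo-8-(7-acetoxy-2-oxo-2H-chromen-8-yl)-3-[(2-oxo-2H-chromen-7-yl)oxy]-2H-chromen-7-yl acetate | CC(=O)Oc1ccc2cc(Oc3ccc4ccc(=O)oc4c3)c(=O)oc2c1-c1c(OC(C)=O)ccc2ccc(=O)oc12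
A1 | alternative 1 | 7-methoxy-8-(4,4,5,5-tetramethyl-1,3,2-dioxaborolan-2-yl)-2H-chromen-2-one | COc1ccc2ccc(=O)oc2c1B1OC(C)(C)C(C)(C)O1
A2 | alternative 1 | 7-ethoxy-8-iodo-3-[(2-oxo-2H-chromen-7-yl)oxy]-2H-chromen-2-one | CCOc1ccc2cc(Oc3ccc4ccc(=O)oc4c3)c(=O)oc2c1I
A3 | alternative 2 | 7-hydroxy-3-[(2-oxo-2H-chromen-7-yl)oxy]-2H-chromen-2-one | O=c1ccc2ccc(Oc3cc4ccc(O)cc4oc3=O)cc2o1
A4 | alternative 2 | 7,7'-dihydroxy-2H,2'H-[8,8'-bichromene]-2,2'-dione | O=c1ccc2ccc(O)c(-c3c(O)ccc4ccc(=O)oc34)c2o1
A5 | alternative 2 | 7,7'-dihydroxy-3,3'-bis[(2-oxo-2H-chromen-7-yl)oxy]-2H,2'H-[8,8'-bichromene]-2,2'-dione | O=c1ccc2ccc(Oc3cc4ccc(O)c(-c5c(O)ccc6cc(Oc7ccc8ccc(=O)oc8c7)c(=O)oc56)c4oc3=O)cc2o1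
A6 | alternative 3 | 2,2'-dihydroxy-6,6'-dimethoxy[1,1'-biphenyl]-3,3'-dicarbaldehyde | COc1ccc(C=O)c(O)c1-c1c(OC)ccc(C=O)c1O
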